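**Remarks.** Atom locants C1–C26 (O18) follow the order of the atoms in the target SMILES; compound numbers are those of the steps below. Assumption: the sense of induction of the two chiral catalysts (steps 3 and 16) is taken from the accepted models for the (S)-oxazaborolidinium and the (S)-p-tol-BINAP copper hydride; if either delivered the mirror image, its antipode would be used.

## Analysis of the target

The target 36 is a C25 alcohol with a linearly fused 5-8-6-5 skeleton: cyclopentane ring A (C5, C6, C23, C24, C25), cyclooctadiene ring B (C2–C7, C9, C22), cyclohexane ring C (C9, C10, C11, C19, C21, C22) and cyclopentanol ring D (C11, C12, C16, C17, C19). It has eight stereocentres (5S, 9S, 11S, 12S, 17R, 19R, 22S, 25S): rings C and D are trans-fused (C20 methyl anti to C11–H), and rings B and C are trans-fused with C7 and C2 both equatorial on the chair of ring C. The C12 isopropyl group is trans to C10, the C17 hydroxyl is cis to C20, and on ring A the C4 branch and the C26 methyl are cis. Ring B is a cycloocta-1,5-diene with a Z trisubstituted alkene C2=C3 and a tetrasubstituted alkene C6=C7 exocyclic to ring A; acid could trigger transannular cyclisation or double-bond migration, so the late steps must stay neutral or basic. The hard points are the medium ring, the geometry of C6=C7 (not controllable in an open chain), and the cis C4/C26 relation, which only arises if hydrogen rather than carbon is the last group delivered to C5. The ring A stereocentres are also remote from those of rings C and D, so each half needs its own source of absolute configuration. The strategy rests on ring D: C17 carries oxygen next to the quaternary C19, and C12 is the fifth atom from C16 along C16–C17–C19–C11–C12, so a carbenoid at C16 of an acyl group on C19 can insert into a C12–H bond of an isobutyl group on C11, which reduces rings C and D to a 1,2-disubstituted cyclohexane.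

## Retrosynthetic reasoning

**C7–C8 (36 ⇐ 35 ⇐ 34).** After removal of the silyl ether of 35, the methyl group C8 is cut from C7. This leads back to enol triflate 34, whose C6=C7 bond lies inside ring B and can therefore only have C5 and C9 cis. A cross-coupling that retains alkene geometry then gives the tetrasubstituted alkene without any open-chain selectivity problem.

**C5–H and C7–O (34 ⇐ 32).** The enol triflate is traced to the ring A enone 32 by conjugate delivery of hydride to C5. This is the only order in which hydrogen enters C5 last, on the face opposite the C26 methyl, leaving C4 and C26 cis. The same event produces the enolate toward C6 and not toward C9, so no regiochemical choice is left.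

**C2=C3 (32 ⇐ 31).** Ring B is opened at its trisubstituted alkene by a metathesis disconnection to dienone 31, which has an isopropenyl group on C22 and an allyl group on C5. The eight-membered ring admits only the Z alkene, and the two arms are held close (trans-diequatorial on ring C, cis across C5=C6).

**C6–C7 (31 ⇐ 30 ⇐ 24 + 29).** Cutting the bond between the ring A alkene carbon and the carbonyl carbon divides the molecule into ring A triflate 29 and hydrindane aldehyde 24. Each fragment gets its own source of absolute configuration, and the union creates only a carbinol centre (in 30) that is oxidised away.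

**Ring A (29 ⇐ 27 ⇐ 25).** Triflate 29 comes from ketone 27 by enolisation toward the substituted carbon C5. Ketone 27 comes from 3-methylcyclopent-2-en-1-one 25 by asymmetric conjugate reduction (C25–H) and allylation of the regiodefined enol derivative (C4–C5). Only C25 has to survive.

**Side arms of ring C (24 ⇐ 23 ⇐ 22).** The formyl group is an ester in 23, and the isopropenyl group is an acetyl group in 22. The acetyl group is chosen because it makes C22 epimerisable, so the trans-diequatorial arrangement of 22 can be reached by equilibration.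

**C9–C7 and C22–C2 (22 ⇐ 20 ⇐ 19 ⇐ 18 ⇐ 15).** An sp2 carbon cannot be put on C22 by enolate alkylation, so C2 is introduced by acylation of ketone 15 at C22 (via enamine 16). The resulting enolised diketone 18 is turned into enol triflate 19, and carbonylation there forms C9–C7. The tetrasubstituted alkene of 20 is then saturated. Regiochemistry rests on the preference of the trans-hydrindanone to enolise toward C22, away from the ring fusion.

**Ring D adjustment (15 ⇐ 14 ⇐ 12).** The C17 ketone of 12 is reduced from the face opposite C20, the ketal is removed and the alcohol is silylated.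

**C12–C16, the key disconnection (12 ⇐ 11).** Ring D is opened between C12 and C16. This gives diazoketone 11, in which the C19 acyl group and the C11 isobutyl group are trans-diequatorial on ring C. The forward reaction must insert the C16 carbenoid into C12–H only, and with the isopropyl group trans to C10.

**Diazoketone (11 ⇐ 9 ⇐ 8 ⇐ 7).** The diazoketone is made from acid 9 through acid chloride 10. The acid comes from aldehyde 7 by oxidation and then ketalisation of keto acid 8. The order matters, since ketalising first would also acetalise the aldehyde.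

**C19–C21 and C10–C11 (7 ⇐ 5 + 2).** Ring C is a Diels–Alder adduct of enal 5 and diene 2. The E geometry of 5 fixes formyl and isobutyl trans, the diene regiochemistry puts oxygen on C9, and a chiral Lewis acid sets both centres.

**Building blocks (5 ⇐ 3 + 4; 2 ⇐ 1).** A crossed aldol route to 5 would have to choose between two enolisable aldehydes and would be unselective, so enal 5 is made by Wittig olefination of 3-methylbutanal 3 with formyl ylide 4. Diene 2 is the silyl dienol ether of but-3-en-2-one 1.

## Alternatives that were turned down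

**Alternative 1:** Rings B and C are cut together at C9–C22 and C4–C5, which leaves two 1,3-diene arms (C22=C2–C3=C4, and C9=C7–C6=C5 with C5=C6 inside ring A) on C19 and C11 of a finished ring D. In the forward direction a zerovalent nickel–phosphine catalyst joins the diene termini in a [4+4] cycloaddition and gives A1 (the same compound as 35) with C2=C3 and C6=C7 already in place.
- For: the step economy is unmatched. One step makes two rings, both alkenes and three stereocentres, and a cycloocta-1,5-diene is the native [4+4] product. On step count it is clearly stronger than the last six steps of the chosen route.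
- Against: the ring A diene must bond at C5 next to the C25 methyl. Carbon would enter anti to that methyl and give the trans C4/C26 relation, while the target needs cis. Nickel [4+4] couplings also tolerate little substitution: one diene here is fully substituted at its internal carbons and must give a tetrasubstituted alkene, so [4+2] modes and open dimers are likely. C9 and C22 depend on two stereodefined trisubstituted dienes and on tether folding, with no later correction possible.
- In its place the chosen strategy offers one separately controllable event per stereocentre: insertion geometry for C12, equilibration for C9 and C22, hydride anti to methyl for C5.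

**Alternative 2:** Ring C is cut at C9–C10. The C10 radical is released by opening a cyclopropane (C12–C10) of a chiral-pool bicyclic ketone that already holds the isopropyl group. In the forward direction a tin hydride chain makes the α-keto radical at C16 from a bromide, the cyclopropylcarbinyl radical opens to a C12=C16 enone, and the primary C10 radical closes 6-endo on C9 of an acrylate tethered to C19, giving A2.
- For: ring D comes from the chiral pool. A2 also carries differentiated one-carbon handles on C9 and C22 straight from the ring closure, which is stronger than the chosen route, where steps 10–15 are spent reaching that stage.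
- Against: the acrylate tether must first be installed on the quaternary carbon next to the ketone. The 6-endo closure of a primary radical on a trisubstituted acrylate competes with 5-exo attack at C22 and with simple reduction. C9 is fixed kinetically. C12 is sp2 in A2, so its configuration and that of C17 are left to later reductions. Tin is used stoichiometrically, and the C22 ester still needs several steps to become isopropenyl.
- In its place the chosen strategy forms C12 with its configuration in the ring-forming step, and reaches C9 and C22 under thermodynamic control from an oxygen placed on C9 by cycloaddition regiochemistry.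

**Alternative 3:** C10–C11 and C19–C21 are cut, so ring D enone A3 is the start and both ring C arms are added in one flask. An allylcopper reagent with a silyl chloride adds to C11 anti to the isopropyl group, and the regenerated lithium enolate is allylated at C19 anti to the new arm, giving A4. Metathesis of the two allyl groups would then close ring C.
- For: stereocontrol in ring D is at least as good as in the chosen route and arguably safer, because C12 is present from the start and C11 and C19 follow by well-understood anti additions. No C–H insertion selectivity is at stake, and the sequence is very short.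
- Against: ring closure leaves an unpolarised C9=C22 alkene. Nothing distinguishes C9 from C22, so attaching C7 and C2 regioselectively and trans has no handle, and A3 itself needs an enantioselective synthesis.
- In its place the chosen strategy has the C9 oxygen, from which C22 acylation and C9 carbonylation follow with defined regiochemistry. The price is the risk of the insertion step.

Key step: step 7

## Route

Step 1
Reactants: 1 but-3-en-2-one
Product: 2 2-[(triisopropylsilyl)oxy]buta-1,3-diene
Conditions: i-Pr3SiOTf, Et3N, Et2O, 0 °C → rt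
Reagents that add atoms: triisopropylsilyl trifluoromethanesulfonate, CC(C)[Si](OS(=O)(=O)C(F)(F)F)(C(C)C)C(C)C
Why: Silyl dienol ether formation by O-silylation of the amine-generated dienolate; the bulky silyl group is chosen because it should survive the strongly acidic cycloaddition catalyst better than a trimethylsilyl ether.

Step 2
Reactants: 3 3-methylbutanal; 4 2-(triphenyl-λ5-phosphanylidene)propanal
Product: 5 (E)-2,5-dimethylhex-2-enal
Conditions: PhMe, 90 °C
Reagents that add atoms: none
Why: Wittig reaction of a stabilised formyl ylide with an aliphatic aldehyde, which should give the E enal; the conjugated, α-branched product is too unreactive to be olefinated again.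

Step 3
Reactants: 5 (E)-2,5-dimethylhex-2-enal; 2 2-[(triisopropylsilyl)oxy]buta-1,3-diene
Product: 7 (1R,2R)-1-methyl-2-(2-methylpropyl)-4-oxocyclohexane-1-carbaldehyde, via silyl enol ether cycloadduct 6 (not isolated)
Conditions: (S)-B-(o-tolyl)oxazaborolidine from (S)-α,α-diphenylprolinol, protonated with Tf2NH (20 mol%), CH2Cl2, −78 → −20 °C; then 1 M HCl, THF, rt
Reagents that add atoms: none
Why: Chiral Lewis acid catalysed Diels–Alder reaction: the cationic oxazaborolidinium binds the formyl group and shields one face of the enal, and the nucleophilic diene terminus bonds to the β-carbon C11, which places oxygen on C9. Suprafacial addition to the E enal fixes the C19 formyl and C11 isobutyl groups trans, and the catalyst sets both centres absolutely. Aqueous acid then hydrolyses the silyl enol ether so that the aldehyde can be oxidised without an enol ether present.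

Step 4
Reactants: 7 (1R,2R)-1-methyl-2-(2-methylpropyl)-4-oxocyclohexane-1-carbaldehyde
Product: 8 (1R,2R)-1-methyl-2-(2-methylpropyl)-4-oxocyclohexane-1-carboxylic acid
Conditions: NaClO2, NaH2PO4, 2-methylbut-2-ene, t-BuOH/H2O, rt
Reagents that add atoms: sodium chlorite, [Na+].[O-]Cl=O
Why: Pinnick oxidation; chlorite oxidises the hindered, non-enolisable aldehyde and leaves the ketone alone, while the alkene removes hypochlorite.

Step 5
Reactants: 8 (1R,2R)-1-methyl-2-(2-methylpropyl)-4-oxocyclohexane-1-carboxylic acid
Product: 9 (7R,8R)-8-methyl-7-(2-methylpropyl)-1,4-dioxaspiro[4.5]decane-8-carboxylic acid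
Conditions: HOCH2CH2OH, TsOH·H2O (cat.), PhH, reflux (Dean–Stark)
Reagents that add atoms: ethane-1,2-diol, OCCO
Why: Acid-catalysed ketalisation with azeotropic removal of water; only the ketone should react, because esterification of the neopentyl-type tertiary acid is much slower. The ketal shields C9 from the carbenoid and from hydride.

Step 6
Reactants: 9 (7R,8R)-8-methyl-7-(2-methylpropyl)-1,4-dioxaspiro[4.5]decane-8-carboxylic acid
Product: 11 2-diazo-1-[(7R,8R)-8-methyl-7-(2-methylpropyl)-1,4-dioxaspiro[4.5]decan-8-yl]ethan-1-one, via acid chloride 10 (not isolated)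
Conditions: 1-chloro-N,N,2-trimethylprop-1-en-1-amine, CH2Cl2, 0 °C → rt; then CH2N2 (3 equiv), Et2O, 0 °C → rt
Reagents that add atoms: diazomethane, C=[N+]=[N-]
Why: The α-chloroenamine makes the acid chloride without liberating HCl, so the ketal is safe; acylation of diazomethane (first stage of the Arndt–Eistert sequence) gives the diazoketone, with a second equivalent taking up HCl.

Step 7
Reactants: 11 2-diazo-1-[(7R,8R)-8-methyl-7-(2-methylpropyl)-1,4-dioxaspiro[4.5]decan-8-yl]ethan-1-one
Product: 12 (3S,3aS,7aR)-7a-methyl-3-(propan-2-yl)hexahydro-1H-indene-1,5(4H)-dione 5-(ethane-1,2-diyl ketal) (trans-fused; ketone at C17, ketal at C9)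
Conditions: Rh2(OAc)4 (1 mol%, divalent rhodium), CH2Cl2, rt, slow addition (0.01 M)
Reagents that add atoms: none
Why: Rh2(OAc)4 decomposes the diazoketone with loss of N2 to an electrophilic rhodium carbenoid at C16, which inserts into a C12–H bond through a three-centre transition state with retention at carbon, forming C12–C16. The closest known reaction type is the dirhodium-catalysed intramolecular 1,5 C–H insertion of α-diazo ketones to cyclopentanones. Ring D closes as a five-membered ring through a six-membered cyclic transition state (C16, C17, C19, C11, C12 and the migrating hydrogen). The fusion is trans because the acyl group on C19 and the isobutyl group on C11 are both equatorial on the chair of ring C, the only chair that avoids an axial isobutyl group beside the ketal. The new stereocentre C12 is set by the chair-like shape of that transition state, in which the isopropyl group takes the pseudo-equatorial position anti to C10 and cis to C11–H (12S). Site selectivity is needed against the tertiary C13–H, which would require a six-membered ring, and against the ring C methylenes C10 and C22, which could only be reached as bridged closures from an axial acyl group; the remaining C–H bonds would close four- or seven-membered rings. Carbenoid dimerisation and O–H insertion are held back by slow addition at high dilution in dry solvent.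

Step 8
Reactants: 12 (3S,3aS,7aR)-7a-methyl-3-(propan-2-yl)hexahydro-1H-indene-1,5(4H)-dione 5-(ethane-1,2-diyl ketal)
Product: 14 (1R,3S,3aS,7aR)-1-hydroxy-7a-methyl-3-(propan-2-yl)octahydro-5H-inden-5-one, via hydroxy ketal 13 (not isolated)
Conditions: NaBH4, MeOH, 0 °C; then 2 M HCl, THF, rt
Reagents that add atoms: water, O
Why: Hydride should attack the cyclopentanone from the face opposite the angular methyl C20, as in 17-keto steroids, so the C17 hydroxyl comes out cis to C20 (17R); the acid added afterwards hydrolyses the ketal (acetal hydrolysis).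

Step 9
Reactants: 14 (1R,3S,3aS,7aR)-1-hydroxy-7a-methyl-3-(propan-2-yl)octahydro-5H-inden-5-one
Product: 15 (1R,3S,3aS,7aR)-1-[(tert-butyldimethylsilyl)oxy]-7a-methyl-3-(propan-2-yl)octahydro-5H-inden-5-one
Conditions: TBSCl, imidazole, DMF, 45 °C
Reagents that add atoms: tert-butyl(chloro)dimethylsilane, CC(C)(C)[Si](C)(C)Cl
Why: Silyl ether formation at the hindered secondary alcohol; the chloride–imidazole system leaves the ketone alone, whereas a silyl triflate would also form a silyl enol ether.

Step 10
Reactants: 15 (1R,3S,3aS,7aR)-1-[(tert-butyldimethylsilyl)oxy]-7a-methyl-3-(propan-2-yl)octahydro-5H-inden-5-one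
Product: 18 1-[(1R,3S,3aS,7aR)-1-[(tert-butyldimethylsilyl)oxy]-5-hydroxy-7a-methyl-3-(propan-2-yl)-2,3,3a,4,7,7a-hexahydro-1H-inden-6-yl]ethan-1-one (enol form of the C22-acetyl C9-ketone), via enamine 16 (not isolated), via acetyl enaminone 17 (not isolated)
Conditions: pyrrolidine, TsOH (cat.), PhH, reflux (Dean–Stark); Ac2O, dioxane, rt; then AcOH/NaOAc/H2O, 50 °C
Reagents that add atoms: acetic anhydride, CC(=O)OC(C)=O; water, O
Why: Stork enamine acylation; the enamine should form toward C22, because a C9=C22 double bond lies opposite the trans ring fusion and avoids the more hindered C10. C-Acylation and hydrolysis then give the 2-acyl ketone, which is held as its enol.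

Step 11
Reactants: 18 1-[(1R,3S,3aS,7aR)-1-[(tert-butyldimethylsilyl)oxy]-5-hydroxy-7a-methyl-3-(propan-2-yl)-2,3,3a,4,7,7a-hexahydro-1H-inden-6-yl]ethan-1-one
Product: 19 (1R,3S,3aS,7aR)-6-acetyl-1-[(tert-butyldimethylsilyl)oxy]-7a-methyl-3-(propan-2-yl)-2,3,3a,4,7,7a-hexahydro-1H-inden-5-yl trifluoromethanesulfonate
Conditions: Tf2O, i-Pr2NEt, CH2Cl2, −78 °C
Reagents that add atoms: trifluoromethanesulfonic anhydride, O=S(=O)(OS(=O)(=O)C(F)(F)F)C(F)(F)F
Why: O-Sulfonylation of the diketone enolate; six-membered 2-acyl ketones react at the ring oxygen (endocyclic enol), which gives the C9 enol triflate, activated for oxidative addition by the β-acetyl group.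

Step 12
Reactants: 19 (1R,3S,3aS,7aR)-6-acetyl-1-[(tert-butyldimethylsilyl)oxy]-7a-methyl-3-(propan-2-yl)-2,3,3a,4,7,7a-hexahydro-1H-inden-5-yl trifluoromethanesulfonate
Product: 20 methyl (1R,3S,3aS,7aR)-6-acetyl-1-[(tert-butyldimethylsilyl)oxy]-7a-methyl-3-(propan-2-yl)-2,3,3a,4,7,7a-hexahydro-1H-indene-5-carboxylate
Conditions: Pd(OAc)2 (5 mol%), dppp (5 mol%), CO (1 atm), MeOH, Et3N, DMF, 60 °C
Reagents that add atoms: carbon monoxide, [C-]#[O+]; methanol, CO
Why: Palladium-catalysed alkoxycarbonylation of an enol triflate (oxidative addition, CO insertion, methanolysis) installs C7 at the ester level, which is inert in the later methylenation.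

Step 13
Reactants: 20 methyl (1R,3S,3aS,7aR)-6-acetyl-1-[(tert-butyldimethylsilyl)oxy]-7a-methyl-3-(propan-2-yl)-2,3,3a,4,7,7a-hexahydro-1H-indene-5-carboxylate
Product: 22 methyl (1R,3S,3aS,5S,6S,7aR)-6-acetyl-1-[(tert-butyldimethylsilyl)oxy]-7a-methyl-3-(propan-2-yl)octahydro-1H-indene-5-carboxylate, via cis keto ester 21 (not isolated)
Conditions: H2 (3 atm), 10% Pd/C, EtOAc, rt; then K2CO3, MeOH, rt
Reagents that add atoms: none
Why: Heterogeneous hydrogenation should add both hydrogens from the face away from the axial angular methyl, leaving the C9 ester equatorial and the C22 acetyl axial. Mild base then epimerises the ketone α-centre C22 to the equatorial position, so both arms end trans-diequatorial under thermodynamic control, as the trans B/C fusion requires.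

Step 14
Reactants: 22 methyl (1R,3S,3aS,5S,6S,7aR)-6-acetyl-1-[(tert-butyldimethylsilyl)oxy]-7a-methyl-3-(propan-2-yl)octahydro-1H-indene-5-carboxylate
Product: 23 methyl (1R,3S,3aS,5S,6S,7aR)-1-[(tert-butyldimethylsilyl)oxy]-7a-methyl-3-(propan-2-yl)-6-(prop-1-en-2-yl)octahydro-1H-indene-5-carboxylate
Conditions: Zn, CH2Br2, TiCl4, THF/CH2Cl2, 0 °C → rt
Reagents that add atoms: dibromomethane, BrCBr
Why: Takai–Lombardo methylenation; the reagent is non-basic, so the ketone is methylenated without enolisation, without Claisen-type attack of the methyl ketone on the neighbouring ester, and without touching the ester.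

Step 15
Reactants: 23 methyl (1R,3S,3aS,5S,6S,7aR)-1-[(tert-butyldimethylsilyl)oxy]-7a-methyl-3-(propan-2-yl)-6-(prop-1-en-2-yl)octahydro-1H-indene-5-carboxylate
Product: 24 (1R,3S,3aS,5S,6S,7aR)-1-[(tert-butyldimethylsilyl)oxy]-7a-methyl-3-(propan-2-yl)-6-(prop-1-en-2-yl)octahydro-1H-indene-5-carbaldehyde
Conditions: i-Bu2AlH (1.1 equiv), CH2Cl2, −78 °C; aq. potassium sodium tartrate work-up
Reagents that add atoms: none
Why: Partial reduction of an ester; the aluminium hemiacetal of this α-branched ester should persist at −78 °C and give the aldehyde only on work-up. C9 stays equatorial, which is also its stable configuration.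

Step 16
Reactants: 25 3-methylcyclopent-2-en-1-one
Product: 27 (2R,3S)-3-methyl-2-(prop-2-en-1-yl)cyclopentan-1-one, via bis(enol) silane 26 (not isolated)
Conditions: CuCl (5 mol%), NaOt-Bu (5 mol%), (S)-p-tol-BINAP (5 mol%), Ph2SiH2 (0.55 equiv), PhMe, 0 °C; then allyl bromide, Bu4N[Ph3SiF2], CH2Cl2, rt
Reagents that add atoms: allyl bromide, C=CCBr
Why: Copper hydride catalysed asymmetric conjugate reduction of a β-substituted cyclopentenone sets C25 (S) and hands the enolate over regiospecifically as a silyl enol ether. Fluoride-triggered enolate allylation then places C4 on C5 trans to the methyl group, a centre that is erased in the next step.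

Step 17
Reactants: 27 (2R,3S)-3-methyl-2-(prop-2-en-1-yl)cyclopentan-1-one
Product: 29 (S)-3-methyl-2-(prop-2-en-1-yl)cyclopent-1-en-1-yl trifluoromethanesulfonate, via trimethylsilyl enol ether 28 (not isolated)
Conditions: TMSCl, NaI, Et3N, MeCN, rt; then MeLi, THF, 0 °C; N-(5-chloropyridin-2-yl)-N-triflyl triflamide (Comins' reagent), −78 → 0 °C
Reagents that add atoms: N-(5-chloropyridin-2-yl)-1,1,1-trifluoro-N-(trifluoromethanesulfonyl)methanesulfonamide, Clc1ccc(N(S(=O)(=O)C(F)(F)F)S(=O)(=O)C(F)(F)F)nc1
Why: Enolisation under equilibrating conditions should favour the more substituted C5=C6 silyl enol ether; methyllithium frees the lithium enolate, which is O-sulfonylated (enol triflate formation). C25 is not acidic and is untouched.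

Step 18
Reactants: 24 (1R,3S,3aS,5S,6S,7aR)-1-[(tert-butyldimethylsilyl)oxy]-7a-methyl-3-(propan-2-yl)-6-(prop-1-en-2-yl)octahydro-1H-indene-5-carbaldehyde; 29 (S)-3-methyl-2-(prop-2-en-1-yl)cyclopent-1-en-1-yl trifluoromethanesulfonate
Product: 30 [(1R,3S,3aS,5S,6S,7aR)-1-[(tert-butyldimethylsilyl)oxy]-7a-methyl-3-(propan-2-yl)-6-(prop-1-en-2-yl)octahydro-1H-inden-5-yl][(S)-3-methyl-2-(prop-2-en-1-yl)cyclopent-1-en-1-yl]methanol (both C7 epimers)
Conditions: CrCl2 (4 equiv, divalent chromium), NiCl2 (2 mol%), DMF, rt
Reagents that add atoms: none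
Why: Nozaki–Hiyama–Kishi coupling: nickel inserts into the enol triflate, and the alkenylchromium species formed by transmetalation adds only to the aldehyde. The neutral conditions leave C9 and C25 untouched, and the new carbinol centre is removed in the next step.

Step 19
Reactants: 30 [(1R,3S,3aS,5S,6S,7aR)-1-[(tert-butyldimethylsilyl)oxy]-7a-methyl-3-(propan-2-yl)-6-(prop-1-en-2-yl)octahydro-1H-inden-5-yl][(S)-3-methyl-2-(prop-2-en-1-yl)cyclopent-1-en-1-yl]methanol (both C7 epimers)
Product: 31 [(1R,3S,3aS,5S,6S,7aR)-1-[(tert-butyldimethylsilyl)oxy]-7a-methyl-3-(propan-2-yl)-6-(prop-1-en-2-yl)octahydro-1H-inden-5-yl][(S)-3-methyl-2-(prop-2-en-1-yl)cyclopent-1-en-1-yl]methanone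
Conditions: Dess–Martin periodinane, NaHCO3, CH2Cl2, 0 °C → rt
Reagents that add atoms: none
Why: Dess–Martin oxidation of the allylic alcohol under buffered, non-basic conditions should give the enone without deprotonating the γ-positions C4 and C25.

Step 20
Reactants: 31 ring-open dienone (C7 ketone, allyl on C5, isopropenyl on C22)
Product: 32 tetracyclic dienone: ring B closed with Z-C2=C3, C5=C6 in ring A conjugated to the C7 ketone, C17 silyl ether
Conditions: second-generation Grubbs catalyst (10 mol%), 1,4-benzoquinone (20 mol%), PhMe (1 mM), 80 °C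
Reagents that add atoms: none
Why: Ring-closing metathesis between the allyl terminus and the isopropenyl group closes the eight-membered ring; the arms are pre-organised (trans-diequatorial on ring C, cis on C5=C6) and the ring size allows only the Z geometry at C2=C3. Benzoquinone suppresses hydride-induced migration of the allyl double bond.

Step 21
Reactants: 32 tetracyclic dienone
Product: 34 (5S)-C6=C7 enol triflate of the tetracycle (triflate oxygen on C7, cis to C23), via dimethylphenylsilyl enol ether 33 (not isolated)
Conditions: [(Ph3P)CuH]6 (10 mol% Cu, monovalent copper), PhMe2SiH, PhMe, rt → 40 °C; then MeLi, THF, 0 °C; Comins' reagent, −78 °C → rt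
Reagents that add atoms: N-(5-chloropyridin-2-yl)-1,1,1-trifluoro-N-(trifluoromethanesulfonyl)methanesulfonamide, Clc1ccc(N(S(=O)(=O)C(F)(F)F)S(=O)(=O)C(F)(F)F)nc1
Why: Copper hydride conjugate reduction (hydrocupration of the enone, then silylation of the copper enolate) should deliver hydride to C5 on the face opposite the adjacent C25 methyl, giving the cis C4/C26 relation (5S). It also forms the C6=C7 enol regiospecifically, with the geometry imposed by ring B. The base-free reduction spares the γ-hydrogens, and methyllithium then frees the enolate for O-triflation.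

Step 22
Reactants: 34 (5S)-C6=C7 enol triflate of the tetracycle
Product: 35 C17 tert-butyldimethylsilyl ether of the target
Conditions: MeZnCl, Pd(PPh3)4 (5 mol%, zerovalent palladium), THF, 60 °C
Reagents that add atoms: methylzinc chloride, C[Zn]Cl
Why: Negishi cross-coupling of the enol triflate replaces oxygen by C8 with retention of the alkene geometry and completes the tetrasubstituted C6=C7 bond.

Step 23
Reactants: 35 C17 tert-butyldimethylsilyl ether of the target
Product: 36 target CNP0541339.1 (5S,9S,11S,12S,17R,19R,22S,25S)
Conditions: Bu4NF, THF, 50 °C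
Reagents that add atoms: none
Why: Fluoride cleaves the hindered silyl ether under non-acidic conditions that cannot isomerise the 1,5-diene of ring B.

## Compound list

1 | but-3-en-2-one | CC(=O)C=C | starting material
2 | 2-[(triisopropylsilyl)oxy]buta-1,3-diene | C=CC(=C)O[Si](C(C)C)(C(C)C)C(C)C | intermediate
3 | 3-methylbutanal | CC(C)CC=O | starting material
4 | 2-(triphenyl-λ5-phosphanylidene)propanal | CC(C=O)=P(c1ccccc1)(c1ccccc1)c1ccccc1 | starting material
5 | (E)-2,5-dimethylhex-2-enal | CC(C)C/C=C(\C)C=O | intermediate
6 | (1R,6R)-1-methyl-6-(2-methylpropyl)-4-[(triisopropylsilyl)oxy]cyclohex-3-ene-1-carbaldehyde | O=C[C@]1(C)CC=C(O[Si](C(C)C)(C(C)C)C(C)C)C[C@H]1CC(C)C | intermediate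
7 | (1R,2R)-1-methyl-2-(2-methylpropyl)-4-oxocyclohexane-1-carbaldehyde | O=C[C@]1(C)CCC(=O)C[C@H]1CC(C)C | intermediate
8 | (1R,2R)-1-methyl-2-(2-methylpropyl)-4-oxocyclohexane-1-carboxylic acid | OC(=O)[C@]1(C)CCC(=O)C[C@H]1CC(C)C | intermediate
9 | (7R,8R)-8-methyl-7-(2-methylpropyl)-1,4-dioxaspiro[4.5]decane-8-carboxylic acid | OC(=O)[C@]1(C)CCC2(OCCO2)C[C@H]1CC(C)C | intermediate
10 | (7R,8R)-8-methyl-7-(2-methylpropyl)-1,4-dioxaspiro[4.5]decane-8-carbonyl chloride | ClC(=O)[C@]1(C)CCC2(OCCO2)C[C@H]1CC(C)C | intermediate
11 | 2-diazo-1-[(7R,8R)-8-methyl-7-(2-methylpropyl)-1,4-dioxaspiro[4.5]decan-8-yl]ethan-1-one | [N-]=[N+]=CC(=O)[C@]1(C)CCC2(OCCO2)C[C@H]1CC(C)C | intermediate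
12 | (3S,3aS,7aR)-7a-methyl-3-(propan-2-yl)hexahydro-1H-indene-1,5(4H)-dione 5-(ethane-1,2-diyl ketal) | O=C1C[C@@H](C(C)C)[C@@H]2CC3(OCCO3)CC[C@@]12C | intermediate
13 | (1R,3S,3aS,7aR)-1-hydroxy-7a-methyl-3-(propan-2-yl)octahydro-5H-inden-5-one ethane-1,2-diyl ketal | O[C@@H]1C[C@@H](C(C)C)[C@@H]2CC3(OCCO3)CC[C@@]12C | intermediate
14 | (1R,3S,3aS,7aR)-1-hydroxy-7a-methyl-3-(propan-2-yl)octahydro-5H-inden-5-one | O[C@@H]1C[C@@H](C(C)C)[C@@H]2CC(=O)CC[C@@]12C | intermediate
15 | (1R,3S,3aS,7aR)-1-[(tert-butyldimethylsilyl)oxy]-7a-methyl-3-(propan-2-yl)octahydro-5H-inden-5-one | CC(C)(C)[Si](C)(C)O[C@@H]1C[C@@H](C(C)C)[C@@H]2CC(=O)CC[C@@]12C | intermediate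
16 | 1-[(1R,3S,3aS,7aR)-1-[(tert-butyldimethylsilyl)oxy]-7a-methyl-3-(propan-2-yl)-2,3,3a,4,7,7a-hexahydro-1H-inden-5-yl]pyrrolidine | CC(C)(C)[Si](C)(C)O[C@@H]1C[C@@H](C(C)C)[C@@H]2CC(N3CCCC3)=CC[C@@]12C | intermediate
17 | 1-[(1R,3S,3aS,7aR)-1-[(tert-butyldimethylsilyl)oxy]-7a-methyl-3-(propan-2-yl)-5-(pyrrolidin-1-yl)-2,3,3a,4,7,7a-hexahydro-1H-inden-6-yl]ethan-1-one | CC(C)(C)[Si](C)(C)O[C@@H]1C[C@@H](C(C)C)[C@@H]2CC(N3CCCC3)=C(C(C)=O)C[C@@]12C | intermediate
18 | 1-[(1R,3S,3aS,7aR)-1-[(tert-butyldimethylsilyl)oxy]-5-hydroxy-7a-methyl-3-(propan-2-yl)-2,3,3a,4,7,7a-hexahydro-1H-inden-6-yl]ethan-1-one | CC(C)(C)[Si](C)(C)O[C@@H]1C[C@@H](C(C)C)[C@@H]2CC(O)=C(C(C)=O)C[C@@]12C | intermediate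
19 | (1R,3S,3aS,7aR)-6-acetyl-1-[(tert-butyldimethylsilyl)oxy]-7a-methyl-3-(propan-2-yl)-2,3,3a,4,7,7a-hexahydro-1H-inden-5-yl trifluoromethanesulfonate | CC(C)(C)[Si](C)(C)O[C@@H]1C[C@@H](C(C)C)[C@@H]2CC(OS(=O)(=O)C(F)(F)F)=C(C(C)=O)C[C@@]12C | intermediate
20 | methyl (1R,3S,3aS,7aR)-6-acetyl-1-[(tert-butyldimethylsilyl)oxy]-7a-methyl-3-(propan-2-yl)-2,3,3a,4,7,7a-hexahydro-1H-indene-5-carboxylate | CC(C)(C)[Si](C)(C)O[C@@H]1C[C@@H](C(C)C)[C@@H]2CC(C(=O)OC)=C(C(C)=O)C[C@@]12C | intermediate
21 | methyl (1R,3S,3aS,5S,6R,7aR)-6-acetyl-1-[(tert-butyldimethylsilyl)oxy]-7a-methyl-3-(propan-2-yl)octahydro-1H-indene-5-carboxylate | CC(C)(C)[Si](C)(C)O[C@@H]1C[C@@H](C(C)C)[C@@H]2C[C@H](C(=O)OC)[C@H](C(C)=O)C[C@@]12C | intermediate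
22 | methyl (1R,3S,3aS,5S,6S,7aR)-6-acetyl-1-[(tert-butyldimethylsilyl)oxy]-7a-methyl-3-(propan-2-yl)octahydro-1H-indene-5-carboxylate | CC(C)(C)[Si](C)(C)O[C@@H]1C[C@@H](C(C)C)[C@@H]2C[C@H](C(=O)OC)[C@@H](C(C)=O)C[C@@]12C | intermediate
23 | methyl (1R,3S,3aS,5S,6S,7aR)-1-[(tert-butyldimethylsilyl)oxy]-7a-methyl-3-(propan-2-yl)-6-(prop-1-en-2-yl)octahydro-1H-indene-5-carboxylate | CC(C)(C)[Si](C)(C)O[C@@H]1C[C@@H](C(C)C)[C@@H]2C[C@H](C(=O)OC)[C@@H](C(C)=C)C[C@@]12C | intermediate
24 | (1R,3S,3aS,5S,6S,7aR)-1-[(tert-butyldimethylsilyl)oxy]-7a-methyl-3-(propan-2-yl)-6-(prop-1-en-2-yl)octahydro-1H-indene-5-carbaldehyde | CC(C)(C)[Si](C)(C)O[C@@H]1C[C@@H](C(C)C)[C@@H]2C[C@H](C=O)[C@@H](C(C)=C)C[C@@]12C | intermediate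
25 | 3-methylcyclopent-2-en-1-one | CC1=CC(=O)CC1 | starting material
26 | bis{[(S)-3-methylcyclopent-1-en-1-yl]oxy}diphenylsilane | C[C@@H]1C=C(O[Si](c2ccccc2)(c2ccccc2)OC2=C[C@@H](C)CC2)CC1 | intermediate
27 | (2R,3S)-3-methyl-2-(prop-2-en-1-yl)cyclopentan-1-one | C=CC[C@H]1C(=O)CC[C@@H]1C | intermediate
28 | (S)-trimethyl{[3-methyl-2-(prop-2-en-1-yl)cyclopent-1-en-1-yl]oxy}silane | C=CCC1=C(O[Si](C)(C)C)CC[C@@H]1C | intermediate
29 | (S)-3-methyl-2-(prop-2-en-1-yl)cyclopent-1-en-1-yl trifluoromethanesulfonate | C=CCC1=C(OS(=O)(=O)C(F)(F)F)CC[C@@H]1C | intermediate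
30 | [(1R,3S,3aS,5S,6S,7aR)-1-[(tert-butyldimethylsilyl)oxy]-7a-methyl-3-(propan-2-yl)-6-(prop-1-en-2-yl)octahydro-1H-inden-5-yl][(S)-3-methyl-2-(prop-2-en-1-yl)cyclopent-1-en-1-yl]methanol (both C7 epimers) | CC(C)(C)[Si](C)(C)O[C@@H]1C[C@@H](C(C)C)[C@@H]2C[C@H](C(O)C3=C(CC=C)[C@@H](C)CC3)[C@@H](C(C)=C)C[C@@]12C | intermediate
31 | [(1R,3S,3aS,5S,6S,7aR)-1-[(tert-butyldimethylsilyl)oxy]-7a-methyl-3-(propan-2-yl)-6-(prop-1-en-2-yl)octahydro-1H-inden-5-yl][(S)-3-methyl-2-(prop-2-en-1-yl)cyclopent-1-en-1-yl]methanone (ring-open dienone) | CC(C)(C)[Si](C)(C)O[C@@H]1C[C@@H](C(C)C)[C@@H]2C[C@H](C(=O)C3=C(CC=C)[C@@H](C)CC3)[C@@H](C(C)=C)C[C@@]12C | intermediate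
32 | tetracyclic dienone (Z-C2=C3, C5=C6, C7 ketone, C17 silyl ether) | C/C1=C/CC2=C(C(=O)[C@H]3C[C@H]4[C@H](C(C)C)C[C@@H](O[Si](C)(C)C(C)(C)C)[C@]4(C)C[C@H]13)CC[C@@H]2C | intermediate
33 | (5S)-C6=C7 dimethylphenylsilyl enol ether of the tetracycle | C/C1=C/C[C@@H]2/C(=C(/O[Si](C)(C)c3ccccc3)[C@H]3C[C@H]4[C@H](C(C)C)C[C@@H](O[Si](C)(C)C(C)(C)C)[C@]4(C)C[C@H]13)CC[C@@H]2C | intermediate
34 | (5S)-C6=C7 enol triflate of the tetracycle | C/C1=C/C[C@@H]2/C(=C(/OS(=O)(=O)C(F)(F)F)[C@H]3C[C@H]4[C@H](C(C)C)C[C@@H](O[Si](C)(C)C(C)(C)C)[C@]4(C)C[C@H]13)CC[C@@H]2C | intermediate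
35 | C17 tert-butyldimethylsilyl ether of the target | C/C1=C/C[C@@H]2/C(=C(/C)[C@H]3C[C@H]4[C@H](C(C)C)C[C@@H](O[Si](C)(C)C(C)(C)C)[C@]4(C)C[C@H]13)CC[C@@H]2C | intermediate
36 | CNP0541339.1 (5S,9S,11S,12S,17R,19R,22S,25S) | C/C1=C/C[C@@H]2/C(=C(/C)[C@H]3C[C@H]4[C@H](C(C)C)C[C@@H](O)[C@]4(C)C[C@H]13)CC[C@@H]2C | target

## Step count and least certain steps

Total step count: 23. Longest linear sequence: 20 steps (steps 2–15, then 18–23); steps 1 and 16–17 are side branches.

**Step 7 (key step).** The acceptor-only carbenoid is very reactive. The most likely failures are dimerisation, competing insertion into the tertiary C13–H bond, and erosion of the C12 selectivity because the transition state is early. The fallback for step 7 uses a more discriminating acceptor/acceptor carbenoid; it sets out from acid 9 and comes back to the route at 12. Acid chloride 10, made as in step 6, is extended with potassium methyl malonate (MgCl2, Et3N) to methyl 3-[(7R,8R)-8-methyl-7-(2-methylpropyl)-1,4-dioxaspiro[4.5]decan-8-yl]-3-oxopropanoate F1 by decarboxylative acylation. Diazo transfer (4-acetamidobenzenesulfonyl azide, Et3N) gives methyl 2-diazo-3-[(7R,8R)-8-methyl-7-(2-methylpropyl)-1,4-dioxaspiro[4.5]decan-8-yl]-3-oxopropanoate F2 as the diazo keto ester. Rh2(OAc)4 should close ring D to the C16-methoxycarbonyl hydrindanone ketal F3 through the same 1,5 insertion, and Krapcho dealkoxycarbonylation (LiCl, wet DMSO, 140 °C) then returns 12.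

**Step 3.** The β-branched, trisubstituted enal may turn over too slowly on the catalyst, which would force temperatures at which enantioselectivity erodes. The fallback for step 3 gives up catalytic induction in favour of a classical resolution; it sets out from 5 and 2 and comes back at 8. The cycloaddition is run with Me2AlCl, followed by the same hydrolysis and oxidation. This gives racemic material, in which 6, 7 and 8 are accompanied by (1S,6S)-1-methyl-6-(2-methylpropyl)-4-[(triisopropylsilyl)oxy]cyclohex-3-ene-1-carbaldehyde F4 as the mirror-image cycloadduct, by (1S,2S)-1-methyl-2-(2-methylpropyl)-4-oxocyclohexane-1-carbaldehyde F5 as the mirror-image keto aldehyde, and by (1S,2S)-1-methyl-2-(2-methylpropyl)-4-oxocyclohexane-1-carboxylic acid F6 as the mirror-image keto acid. Salt formation with (R)-1-phenylethan-1-amine gives (R)-1-phenylethan-1-aminium (1R,2R)-1-methyl-2-(2-methylpropyl)-4-oxocyclohexane-1-carboxylate F7 from 8 and (R)-1-phenylethan-1-aminium (1S,2S)-1-methyl-2-(2-methylpropyl)-4-oxocyclohexane-1-carboxylate F8 from the mirror-image acid. These diastereomeric salts are separated by crystallisation, and acidification of the former returns 8.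

**Step 17.** Equilibrating enolisation may not be fully regioselective, so part of the material would enolise toward C23 and give the isomeric triflate. The fallback for step 17 makes the C5=C6 enolate by conjugate addition; it sets out from silane 26 and comes back at 29. Dimethyl(methylidene)ammonium iodide gives the Mannich base (2S,3S)-2-[(dimethylamino)methyl]-3-methylcyclopentan-1-one F9 after aqueous work-up. Quaternisation with MeI gives 1-[(1S,2S)-2-methyl-5-oxocyclopentyl]-N,N,N-trimethylmethanaminium iodide F10 as the methiodide, and elimination with NaHCO3 gives (S)-3-methyl-2-methylidenecyclopentan-1-one F11 as the exocyclic enone, which is used cold and at once because it can isomerise into the ring. Addition of (CH2=CH)2CuLi and trapping of the regiodefined enolate with Comins' reagent returns 29.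

**Step 20.** The cross-conjugated dienone may close slowly at the hindered isopropenyl group, so oligomerisation and migration of the allyl double bond into conjugation could take over. The fallback for step 20 closes the ring on the more flexible sp3 carbinol; it sets out from 30 and comes back at 32. The same metathesis catalyst should give the tetracyclic C7 carbinol F12 with ring B closed, and Dess–Martin oxidation returns 32.

**Step 21.** The tetrasubstituted enone may react sluggishly, and the fold of ring B may weaken the facial preference at C5 that the C25 methyl exerts. The fallback for step 21 moves the hydride delivery to the ring-open stage, where only that methyl group differentiates the faces; it sets out from 31 and comes back at 34. Stoichiometric [(Ph3P)CuH]6 (monovalent copper) in moist benzene reduces the enone and protonates the copper enolate in the flask, which gives the ring-open saturated ketone F13 with C5–H anti to the C25 methyl. Ring-closing metathesis with second-generation Grubbs catalyst gives the ring B ketone F14 with C5–H in place. Thermodynamic enolisation (KH, THF), which should prefer the double bond exocyclic to the five-membered ring over one exocyclic to ring C, and Comins' reagent then return 34.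

## Further compounds

F1 | step 7 | methyl 3-[(7R,8R)-8-methyl-7-(2-methylpropyl)-1,4-dioxaspiro[4.5]decan-8-yl]-3-oxopropanoate | COC(=O)CC(=O)[C@]1(C)CCC2(OCCO2)C[C@H]1CC(C)C
F2 | step 7 | methyl 2-diazo-3-[(7R,8R)-8-methyl-7-(2-methylpropyl)-1,4-dioxaspiro[4.5]decan-8-yl]-3-oxopropanoate | COC(=O)C(=[N+]=[N-])C(=O)[C@]1(C)CCC2(OCCO2)C[C@H]1CC(C)C
F3 | step 7 | C16-methoxycarbonyl hydrindanone ketal (ring D β-keto ester, C16 epimers) | O=C1C(C(=O)OC)[C@@H](C(C)C)[C@@H]2CC3(OCCO3)CC[C@@]12C
F4 | step 3 | (1S,6S)-1-methyl-6-(2-methylpropyl)-4-[(triisopropylsilyl)oxy]cyclohex-3-ene-1-carbaldehyde | O=C[C@@]1(C)CC=C(O[Si](C(C)C)(C(C)C)C(C)C)C[C@@H]1CC(C)C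
F5 | step 3 | (1S,2S)-1-methyl-2-(2-methylpropyl)-4-oxocyclohexane-1-carbaldehyde | O=C[C@@]1(C)CCC(=O)C[C@@H]1CC(C)C
F6 | step 3 | (1S,2S)-1-methyl-2-(2-methylpropyl)-4-oxocyclohexane-1-carboxylic acid | OC(=O)[C@@]1(C)CCC(=O)C[C@@H]1CC(C)C
F7 | step 3 | (R)-1-phenylethan-1-aminium (1R,2R)-1-methyl-2-(2-methylpropyl)-4-oxocyclohexane-1-carboxylate | C[C@@H]([NH3+])c1ccccc1.[O-]C(=O)[C@]1(C)CCC(=O)C[C@H]1CC(C)C
F8 | step 3 | (R)-1-phenylethan-1-aminium (1S,2S)-1-methyl-2-(2-methylpropyl)-4-oxocyclohexane-1-carboxylate | C[C@@H]([NH3+])c1ccccc1.[O-]C(=O)[C@@]1(C)CCC(=O)C[C@@H]1CC(C)C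
F9 | step 17 | (2S,3S)-2-[(dimethylamino)methyl]-3-methylcyclopentan-1-one | CN(C)C[C@H]1C(=O)CC[C@@H]1C
F10 | step 17 | 1-[(1S,2S)-2-methyl-5-oxocyclopentyl]-N,N,N-trimethylmethanaminium iodide | C[N+](C)(C)C[C@H]1C(=O)CC[C@@H]1C.[I-]
F11 | step 17 | (S)-3-methyl-2-methylidenecyclopentan-1-one | C=C1C(=O)CC[C@@H]1C
F12 | step 20 | tetracyclic C7 carbinol (ring B closed, C5=C6, both C7 epimers) | C/C1=C/CC2=C(C(O)[C@H]3C[C@H]4[C@H](C(C)C)C[C@@H](O[Si](C)(C)C(C)(C)C)[C@]4(C)C[C@H]13)CC[C@@H]2C
F13 | step 21 | ring-open saturated ketone (5S, C6 epimers) | CC(C)(C)[Si](C)(C)O[C@@H]1C[C@@H](C(C)C)[C@@H]2C[C@H](C(=O)C3CC[C@H](C)[C@@H]3CC=C)[C@@H](C(C)=C)C[C@@]12C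
F14 | step 21 | ring B ketone with C5–H in place (5S, C6 epimers) | C/C1=C/C[C@@H]2C(C(=O)[C@H]3C[C@H]4[C@H](C(C)C)C[C@@H](O[Si](C)(C)C(C)(C)C)[C@]4(C)C[C@H]13)CC[C@@H]2C
A1 | alternative 1 | C17 tert-butyldimethylsilyl ether of the target | C/C1=C/C[C@@H]2/C(=C(/C)[C@H]3C[C@H]4[C@H](C(C)C)C[C@@H](O[Si](C)(C)C(C)(C)C)[C@]4(C)C[C@H]13)CC[C@@H]2C
A2 | alternative 2 | methyl 6-{[(tert-butyldimethylsilyl)oxy]methyl}-3a-methyl-3-oxo-1-(propan-2-yl)-3a,4,5,6,7,7a-hexahydro-3H-indene-5-carboxylate (trans-fused) | CC(C)(C)[Si](C)(C)OC[C@H]1C[C@H]2C(C(C)C)=CC(=O)[C@]2(C)C[C@@H]1C(=O)OC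
A3 | alternative 3 | (S)-2-methyl-4-(propan-2-yl)cyclopent-2-en-1-one | CC1=C[C@H](C(C)C)CC1=O
A4 | alternative 3 | 2-methyl-4-(propan-2-yl)-2,3-di(prop-2-en-1-yl)cyclopentan-1-one | C=CC[C@H]1[C@H](C(C)C)CC(=O)[C@]1(C)CC=C
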